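Ring C (O1–C2–C3–C4–C4a–C8a) is treated as the formal [4+2] adduct of a cationic 2-oxadiene, the O-aryl oxocarbenium ion C4a=C8a–O1=C2, and a two-carbon ketene equivalent that supplies C3 and C4. The step exploits two features: ring A is mirror-symmetric and triply oxygen-activated at C4a, and C4 is a ketone flanked by the C3 methylene, which a terminal ynamide delivers at the right oxidation level. A chiral Brønsted acid ionises an acyclic O-aryl O-acetyl acetal of veratraldehyde; the ynamide attacks C2 (C2–C3) and ring A closes on the keteniminium ion (C4–C4a), setting C2 under catalyst control. Hydrolysis and debenzylation finish the route.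

Key step: step 3

Assumption: the sense of induction of the chiral acid cannot be predicted with certainty, so the catalyst antipode that leads to 2S is meant; benzyl ether 1 is taken as commercial (otherwise one benzylation of syringaldehyde).

Step 1
Reactants: 1 4-(benzyloxy)-3,5-dimethoxybenzaldehyde
Product: 3 4-(benzyloxy)-3,5-dimethoxyphenol, via aryl formate 2 (not isolated)
Conditions: mCPBA, CH2Cl2, 0 °C → rt; then K2CO3 (cat.), MeOH, rt
Reagents that add atoms: mCPBA, O=C(OO)c1cccc(Cl)c1
Why: Baeyer–Villiger oxidation of an electron-rich benzaldehyde proceeds with aryl migration to the aryl formate, which mild methanolysis cleaves to the phenol while the benzyl and methyl ethers stay intact.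

Step 2
Reactants: 3 4-(benzyloxy)-3,5-dimethoxyphenol; 4 3,4-dimethoxybenzaldehyde (veratraldehyde)
Product: 6 racemic [4-(benzyloxy)-3,5-dimethoxyphenoxy](3,4-dimethoxyphenyl)methyl acetate, via bromo acetate 5 (not isolated)
Conditions: 4, AcBr, ZnCl2 (cat.), CH2Cl2, 0 °C; then 3, iPr2NEt, CH2Cl2, −40 → 0 °C
Reagents that add atoms: acetyl bromide, CC(=O)Br
Why: Acyl bromides add to aldehydes to give α-bromoalkyl esters, and the highly ionisable benzylic bromide of 5 should O-alkylate the amine-activated phenol as in the preparation of acyloxymethyl aryl ethers, giving the O-aryl O-acetyl acetal whose stereocentre is erased on ionisation in step 3.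

Step 3
Reactants: 6 racemic [4-(benzyloxy)-3,5-dimethoxyphenoxy](3,4-dimethoxyphenyl)methyl acetate; 7 N-ethynyl-N,4-dimethylbenzenesulfonamide
Product: 9 (2S)-6-(benzyloxy)-2-(3,4-dimethoxyphenyl)-5,7-dimethoxychroman-4-one, via chromenyl sulfonamide 8 (not isolated)
Conditions: 7 (2.5 equiv), IDPi acid (confined BINOL-derived imidodiphosphorimidate, N-triflyl core, 5 mol%, the enantiomer that leads to 2S), toluene, −60 °C; then 1 M aq. HCl, THF, 0 °C → rt
Reagents that add atoms: water, O
Why: Proposed new method: the chiral acid should ionise 6 by loss of acetate to an O-aryl oxocarbenium ion held as a contact ion pair with the confined anion, the polarised ynamide 7 attacks C2 through its terminal carbon (C2–C3), the resulting N-sulfonyl keteniminium ion is captured by the ortho carbon of ring A (C4–C4a), proton loss returns the acid, and aqueous acid hydrolyses enamide 8 to the C4 ketone. The closest known reaction types are the Lewis-acid-mediated oxa-Povarov reaction (formal [4+2] of aryl 2-oxadiene oxocarbenium ions with alkenes), Povarov-type annulations of ynamides with N-aryl iminium ions, and enantioselective additions to oxocarbenium ions paired with confined chiral anions. Ring C is closed by Friedel–Crafts attack of C4a on the keteniminium carbon C4 (6-exo-dig with respect to the C=N bond), which completes the formal [4+2] between the cationic 2-oxadiene C4a=C8a–O1=C2 and the alkyne. The C2 stereocentre is set in the C2–C3 bond formation by the chiral anion, which is to shield the Re face so that the ynamide adds to the Si face (priority order O > aryl > H) and gives 2S; the later events occur at C3, C4 and C4a and do not touch it. The step needs ionisation towards the O-aryl cation (secured by acetate being a far better leaving group than the aryloxide), carbon capture of the keteniminium ion by C4a in preference to the ether oxygen or the dimethoxyphenyl ring (secured by the ortho/para activation of C4a by three oxygens and the six-membered closure), and no regiochemical choice in ring A (its two ortho carbons are equivalent by symmetry).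

Step 4
Reactants: 9 (2S)-6-(benzyloxy)-2-(3,4-dimethoxyphenyl)-5,7-dimethoxychroman-4-one
Product: 10 (2S)-2-(3,4-dimethoxyphenyl)-6-hydroxy-5,7-dimethoxychroman-4-one
Conditions: H2 (1 atm), 10% Pd/C, EtOAc, rt
Reagents that add atoms: none
Why: Hydrogenolysis of the benzyl aryl ether over Pd/C under neutral conditions should free the C6 phenol without the base that would open the pyranone ring and racemise C2.

Compound list
1 | 4-(benzyloxy)-3,5-dimethoxybenzaldehyde | O=Cc1cc(OC)c(OCc2ccccc2)c(OC)c1 | starting material
2 | 4-(benzyloxy)-3,5-dimethoxyphenyl formate | O=COc1cc(OC)c(OCc2ccccc2)c(OC)c1 | intermediate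
3 | 4-(benzyloxy)-3,5-dimethoxyphenol | Oc1cc(OC)c(OCc2ccccc2)c(OC)c1 | intermediate
4 | 3,4-dimethoxybenzaldehyde (veratraldehyde) | COc1ccc(C=O)cc1OC | starting material
5 | bromo(3,4-dimethoxyphenyl)methyl acetate (racemic) | CC(=O)OC(Br)c1ccc(OC)c(OC)c1 | intermediate
6 | [4-(benzyloxy)-3,5-dimethoxyphenoxy](3,4-dimethoxyphenyl)methyl acetate (racemic) | CC(=O)OC(Oc1cc(OC)c(OCc2ccccc2)c(OC)c1)c1ccc(OC)c(OC)c1 | intermediate
7 | N-ethynyl-N,4-dimethylbenzenesulfonamide | C#CN(C)S(=O)(=O)c1ccc(C)cc1 | starting material
8 | N-[(2S)-6-(benzyloxy)-2-(3,4-dimethoxyphenyl)-5,7-dimethoxy-2H-chromen-4-yl]-N,4-dimethylbenzenesulfonamide | COc1ccc([C@@H]2C=C(N(C)S(=O)(=O)c3ccc(C)cc3)c3c(cc(OC)c(OCc4ccccc4)c3OC)O2)cc1OC | intermediate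
9 | (2S)-6-(benzyloxy)-2-(3,4-dimethoxyphenyl)-5,7-dimethoxychroman-4-one | COc1ccc([C@@H]2CC(=O)c3c(cc(OC)c(OCc4ccccc4)c3OC)O2)cc1OC | intermediate
10 | (2S)-2-(3,4-dimethoxyphenyl)-6-hydroxy-5,7-dimethoxychroman-4-one | COc1ccc([C@@H]2CC(=O)c3c(cc(OC)c(O)c3OC)O2)cc1OC | target

Total step count: 4 steps.
Longest linear sequence: 4 steps (1 → 3 → 6 → 9 → 10).

Steps most likely to fail

1. Step 3. Facial discrimination within the oxocarbenium–anion pair may be insufficient. The keteniminium ion may also be diverted, by capture at the ether oxygen with ring opening, by attack of the dimethoxyphenyl ring, or by acid-induced self-reaction of the ynamide (the excess of 7 is meant to absorb such losses). The fallback replaces the annulation by a catalyst-controlled conjugate arylation, all of it known chemistry, and sets out from phenol 3. Friedel–Crafts C-acetylation ortho to the hydroxyl (Ac2O, BF3·OEt2, 0 °C → rt, aqueous work-up) should give 1-[3-(benzyloxy)-6-hydroxy-2,4-dimethoxyphenyl]ethan-1-one F1. Condensation with N,N-dimethylformamide dimethyl acetal (toluene, 90 °C) should give the enaminone (E)-1-[3-(benzyloxy)-6-hydroxy-2,4-dimethoxyphenyl]-3-(dimethylamino)prop-2-en-1-one F2, which should close under acid (HCl, CH2Cl2, rt) to 6-(benzyloxy)-5,7-dimethoxy-4H-chromen-4-one F3. Rh-catalysed asymmetric 1,4-addition of (3,4-dimethoxyphenyl)boronic acid ([Rh(OH)(cod)]2, an electron-poor atropisomeric bisphosphine such as MeO-F12-BIPHEP in the antipode that leads to 2S, toluene–H2O) then comes back to the route at flavanone 9.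

2. Step 2. The ionisable bromide may C-alkylate the electron-rich phenol, formation of bromo acetate 5 may be incomplete so that residual acetyl bromide O-acetylates 3, and acetal 6 may ionise or hydrolyse during isolation. The fallback builds the acetoxy acetal by oxidative decarboxylation instead and sets out from phenol 3. Commercial methyl (3,4-dimethoxyphenyl)acetate is brominated at the benzylic carbon (NBS, AIBN, PhCF3, reflux) to methyl 2-bromo-2-(3,4-dimethoxyphenyl)acetate F4. Williamson alkylation of 3 with it (K2CO3, acetone, rt) should give methyl 2-[4-(benzyloxy)-3,5-dimethoxyphenoxy]-2-(3,4-dimethoxyphenyl)acetate F5. Saponification (LiOH, THF–H2O, then mild acidification) should give 2-[4-(benzyloxy)-3,5-dimethoxyphenoxy]-2-(3,4-dimethoxyphenyl)acetic acid F6. Oxidative decarboxylation with Pb(OAc)4 (pyridine, benzene, rt), the standard conversion of α-alkoxy acids into α-acetoxy ethers, comes back to the route at acetal 6.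

3. Step 4. Hydrogenolytic cleavage of the benzylic C2–O1 bond or reduction of the C4 carbonyl may compete with removal of the benzyl ether. The fallback changes from reductive to Lewis-acid-mediated debenzylation; it sets out from 9 and comes back directly at 10. The reagents are BCl3 with pentamethylbenzene as benzyl cation scavenger in CH2Cl2 at −78 °C, quenched cold so that the 5-methoxy group next to the carbonyl is not cleaved. No new compound is formed on the way.

Further compounds
F1 | step 3 | 1-[3-(benzyloxy)-6-hydroxy-2,4-dimethoxyphenyl]ethan-1-one | CC(=O)c1c(O)cc(OC)c(OCc2ccccc2)c1OC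
F2 | step 3 | (E)-1-[3-(benzyloxy)-6-hydroxy-2,4-dimethoxyphenyl]-3-(dimethylamino)prop-2-en-1-one | CN(C)/C=C/C(=O)c1c(O)cc(OC)c(OCc2ccccc2)c1OC
F3 | step 3 | 6-(benzyloxy)-5,7-dimethoxy-4H-chromen-4-one | O=c1ccoc2cc(OC)c(OCc3ccccc3)c(OC)c12
F4 | step 2 | methyl 2-bromo-2-(3,4-dimethoxyphenyl)acetate (racemic) | COC(=O)C(Br)c1ccc(OC)c(OC)c1
F5 | step 2 | methyl 2-[4-(benzyloxy)-3,5-dimethoxyphenoxy]-2-(3,4-dimethoxyphenyl)acetate (racemic) | COC(=O)C(Oc1cc(OC)c(OCc2ccccc2)c(OC)c1)c1ccc(OC)c(OC)c1
F6 | step 2 | 2-[4-(benzyloxy)-3,5-dimethoxyphenoxy]-2-(3,4-dimethoxyphenyl)acetic acid (racemic) | OC(=O)C(Oc1cc(OC)c(OCc2ccccc2)c(OC)c1)c1ccc(OC)c(OC)c1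
F0 | step 4 | none | none
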